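**Plan**

- Retrosynthetic cuts, in order: the C3–aroyl bond and the C1–prenyl bond (late lithiations); then, in one operation, C1–C8 and C9–C5; then C3–C4 (dienolate cross-coupling), C5–prenyl and C7–geranyl (enolate alkylations).
- Forward: a δ-lactone holding C4–C8 is made first and converted into a 3,4-dihydro-2H-pyran whose ring oxygen ties C4 to C8 and whose C4 carries a CH2–dioxinone (C3, C2, C1, C9). Heating then closes ring A (C9–C5) and ring B (C1–C8) in one flask.
- Enabling feature: without its C1-prenyl and C3-aroyl groups, ring A (C1, C2, C3, C4, C5, C9) is a cyclohexane-1,3,5-trione whose only sp3 carbon is C5, with a mirror plane through C5 and C2. C8 is a tertiary carbon held 1,5 to C1 through C6–C7.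
- Consequence: a C4=C5 enol ether can be C-acylated by a C9 ketene, and the tert-alkyl O–C8 bond that held this enol ether in place can then hand C8 to C1 as a cation.
- Stereochemistry: C7 comes from an Evans alkylation with geranyl bromide, which also supplies the (E)-olefin. C1 and C5 follow from C7 in the key step (chair, geranyl equatorial). The C5 centre of earlier intermediates is erased at the enol ether stage, so its epimers converge.
- Helpers removed later: the pyran oxygen bridge and acetone (key step), the methyl enol ether and the silyl ethers (last step).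

Key step: step 8

Remark: C1–C9 are the bicyclo[3.3.1]nonane atoms of the target (C1 bridgehead next to CMe2, C2–C4 the β-diketone carbons, C5 the other bridgehead, C7 the geranyl-bearing CH, C8 the CMe2 carbon, C9 the bridging C=O) and are used for the corresponding atoms of every intermediate. Prenyl = 3-methylbut-2-en-1-yl; geranyl = (2E)-3,7-dimethylocta-2,6-dien-1-yl.

**Route**

Step 1
Reactants: 1 (4R)-4-benzyl-1,3-oxazolidin-2-one; 2 5-tert-butoxy-5-oxopentanoic acid
Product: 3 tert-butyl 5-[(4R)-4-benzyl-2-oxo-1,3-oxazolidin-3-yl]-5-oxopentanoate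
Conditions: DCC, DMAP (cat.), CH2Cl2, 0 °C to rt
Reagents that add atoms: none
Why: Steglich-type N-acylation of the oxazolidinone by the free acid end of the glutarate half ester should give the imide without touching the tert-butyl ester; no stereocentre is formed.

Step 2
Reactants: 3 imide; 4 geranyl bromide
Product: 5 tert-butyl (4S,6E)-4-{[(4R)-4-benzyl-2-oxo-1,3-oxazolidin-3-yl]carbonyl}-7,11-dimethyldodeca-6,10-dienoate
Conditions: NaHMDS, THF, −78 °C; then 4, −78 to −40 °C
Reagents that add atoms: none
Why: Evans alkylation, in which the chelated (Z)-sodium enolate of the imide (far more acidic than the ester α-CH2) should take the allylic bromide on the face away from the benzyl group, setting the future C7 and carrying the (E)-olefin in unchanged.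

Step 3
Reactants: 5 alkylated imide
Product: 6 5-tert-butyl 1-methyl (2S)-2-geranylpentanedioate
Conditions: NaOMe (0.3 equiv), MeOH, 0 °C
Reagents that add atoms: methanol, CO
Why: methoxide-catalysed exocyclic transesterification of the N-acyloxazolidinone should release the auxiliary and leave the tert-butyl ester and the C7 centre intact at low temperature.

Step 4
Reactants: 6 mixed diester
Product: 8 (5S)-5-geranyl-6,6-dimethyloxan-2-one, via hydroxy ester 7 (not isolated)
Conditions: MeMgBr (3.5 equiv), CeCl3, THF, −78 to 0 °C; then 40 °C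
Reagents that add atoms: methylmagnesium bromide, C[Mg]Br
Why: double Grignard addition to the methyl ester only (the cerium additive suppresses enolisation next to C7) should give the tertiary alkoxide of 7, which lactonises onto the tert-butyl ester with help from the gem-dimethyl effect; this installs C8 with both methyl groups and its oxygen.

Step 5
Reactants: 8 lactone; 9 prenyl bromide
Product: 10 (3RS,5R)-5-geranyl-6,6-dimethyl-3-prenyloxan-2-one
Conditions: LDA, THF, −78 °C; then 9, DMPU, −78 to −20 °C
Reagents that add atoms: none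
Why: lactone enolate alkylation with an allylic bromide should put the prenyl group on the future C5; the new centre needs no control because it becomes sp2 in step 6.

Step 6
Reactants: 10 prenyl lactone
Product: 11 (3R)-3-geranyl-2,2-dimethyl-5-prenyl-3,4-dihydro-2H-pyran-6-yl diphenyl phosphate
Conditions: KHMDS, THF/HMPA, −78 °C; then (PhO)2P(O)Cl
Reagents that add atoms: diphenyl chlorophosphate, O=P(Cl)(Oc1ccccc1)Oc1ccccc1
Why: O-phosphorylation of the potassium lactone enolate should give the cyclic ketene acetal phosphate, which fixes the double bond at C4=C5 and makes both C5 epimers of 10 converge.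

Step 7
Reactants: 11 ketene acetal phosphate; 12 2,2,6-trimethyl-4H-1,3-dioxin-4-one
Product: 14 6-{[(3R)-3-geranyl-2,2-dimethyl-5-prenyl-3,4-dihydro-2H-pyran-6-yl]methyl}-2,2-dimethyl-4H-1,3-dioxin-4-one, via chlorozinc dienolate 13 (not isolated)
Conditions: 12, LDA, THF, −78 °C; ZnCl2; then 11, Pd2(dba)3 (2.5 mol %), P(t-Bu)3 (10 mol %), THF, 40 °C; neutral work-up
Reagents that add atoms: none
Why: Negishi-type cross-coupling, in which zerovalent palladium should insert into the C4–O(phosphate) bond and couple with the zinc dienolate at its unhindered γ-CH2 terminus (as in γ-arylation of dienolates), joining C3 to C4 while the ring double bond stays at C4=C5.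

Step 8
Reactants: 14 dihydropyranylmethyl dioxinone
Product: 18 (1R,5S,7R)-7-geranyl-8,8-dimethyl-5-prenylbicyclo[3.3.1]nonane-2,4,9-trione, via acylketene 15 (not isolated), via cation–enolate zwitterion 16 (not isolated), via oxa-bridged enol ether 17 (not isolated)
Conditions: PhMe (2 mM), 110 °C; then Sc(OTf)3 (5 mol %), 0 °C
Reagents that add atoms: none
Why: Proposed new method: at 110 °C the dioxinone should lose acetone (retro-[4+2]) to give acylketene 15, whose ketene carbon (C9) is attacked by C5, the nucleophilic carbon of the ring enol ether, because O4 is alkylated and cannot be acylated to a pyrone; the tert-alkyl oxocarbenium ion so formed should then expel C8 as a tertiary cation beside the enolate of a 4,4-disubstituted cyclohexane-1,3,5-trione (16), and this cation alkylates the trione α-carbon C1. The closest known reaction types are the C-acylation ([4+2] addition) of thermally generated acylketenes by enol ethers, the ionisation of tert-alkyl enol ethers, and the cation–enol cyclisation of dearomatised 4,4-dialkyl phloroglucinol triones to bicyclo[3.3.1]nonane-2,4,9-triones. Ring A closes by six-membered attack of the endocyclic enol ether on the ketene carbon (6-(enolendo)-exo-trig), and ring B by six-membered (enolendo) capture of the exocyclic tertiary cation through a chair. In 16 ring A has a mirror plane through C5 and C2, so C5 is not yet a stereocentre; the C7 centre alone decides, by keeping the geranyl group equatorial in that chair, which of the two diastereotopic α-carbons (each flanked by a carbonyl that then becomes C9) bonds to C8, and this fixes C1 and C5 (necessarily cis across the bicycle) relative to C7 with geranyl exo. O-capture of the cation gives the oxa-bridged enol ether 17, a reversible side channel that Sc(OTf)3 should re-ionise, so material funnels to C-alkylated 18. The step needs C- over O-acylation, attack at C5 and not C3, and a cation made without protons so that the prenyl and geranyl olefins and the C7–H centre survive; the ring enol ether (C4=C5 fixed, O4 blocked) and the neutral thermal, then mildly Lewis acidic, conditions are meant to secure these.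

Step 9
Reactants: 18 bicyclic trione
Product: 19 (1R,5S,7R)-7-geranyl-2-methoxy-8,8-dimethyl-5-prenylbicyclo[3.3.1]non-2-ene-4,9-dione
Conditions: Me2SO4, K2CO3, acetone, rt
Reagents that add atoms: dimethyl sulfate, COS(=O)(=O)OC
Why: O-methylation of the enolised 1,3-diketone with a hard electrophile should occur mainly at the less hindered O2 (next to C1–H, away from the quaternary C5); any O4-methyl isomer is separated and returned to 18 by hydrolysis.

Step 10
Reactants: 19 methyl enol ether; 9 prenyl bromide
Product: 20 (1R,5S,7R)-7-geranyl-2-methoxy-8,8-dimethyl-1,5-diprenylbicyclo[3.3.1]non-2-ene-4,9-dione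
Conditions: LDA, THF, −78 °C; then 9, −78 to 0 °C
Reagents that add atoms: none
Why: bridgehead lithiation at C1 (the only sp3 C–H flanked by C9=O and the vinylogous ester) followed by SN2 alkylation with the allylic bromide should install the second prenyl group; the configuration at C1 is dictated by the bicycle.

Step 11
Reactants: 21 3,4-dihydroxybenzoic acid
Product: 22 tert-butyldimethylsilyl 3,4-bis(tert-butyldimethylsilyloxy)benzoate
Conditions: TBSCl (3.3 equiv), imidazole, DMF, rt
Reagents that add atoms: tert-butyldimethylsilyl chloride, CC(C)(C)[Si](C)(C)Cl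
Why: exhaustive silylation protects both phenols as ethers that withstand the lithium amide of step 13 and fall to hydroxide in step 14.

Step 12
Reactants: 22 tris-silyl compound
Product: 23 3,4-bis(tert-butyldimethylsilyloxy)benzoyl chloride
Conditions: (COCl)2, DMF (cat.), CH2Cl2, 0 °C to rt
Reagents that add atoms: oxalyl chloride, O=C(Cl)C(=O)Cl
Why: the silyl ester should be converted directly into the acid chloride by the Vilsmeier-type chlorinating species under neutral conditions that spare the aryl silyl ethers.

Step 13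
Reactants: 20 diprenyl enol ether; 23 aroyl chloride
Product: 24 (1R,5R,7R)-3-[3,4-bis(tert-butyldimethylsilyloxy)benzoyl]-7-geranyl-2-methoxy-8,8-dimethyl-1,5-diprenylbicyclo[3.3.1]non-2-ene-4,9-dione
Conditions: LiTMP, THF, −78 °C; then 23
Reagents that add atoms: none
Why: vinylic lithiation at C3 (the only acidic C–H left, α to the vinylogous ester carbonyl) and C-acylation by the acid chloride should install the aroyl group without touching any stereocentre.

Step 14
Reactants: 24 protected precursor
Product: 25 oblongifolin B, (1S,5S,7R)-3-(3,4-dihydroxybenzoyl)-7-geranyl-4-hydroxy-8,8-dimethyl-1,5-diprenylbicyclo[3.3.1]non-3-ene-2,9-dione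
Conditions: LiOH, dioxane/H2O (degassed), 90 °C; then aq. HCl
Reagents that add atoms: lithium hydroxide, [Li+].[OH-]
Why: hydroxide should add to C2 of the vinylogous ester and expel methoxide (addition–elimination) and cleave both aryl silyl ethers, the resulting polyanion resisting retro-Claisen cleavage until acidification; the enol drawn for the target is one of two rapidly interconverting tautomers.

**Compound list**

1 | (4R)-4-benzyl-1,3-oxazolidin-2-one | O=C1N[C@H](Cc2ccccc2)CO1 | starting material
2 | 5-tert-butoxy-5-oxopentanoic acid | CC(C)(C)OC(=O)CCCC(=O)O | starting material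
3 | tert-butyl 5-[(4R)-4-benzyl-2-oxo-1,3-oxazolidin-3-yl]-5-oxopentanoate | CC(C)(C)OC(=O)CCCC(=O)N1C(=O)OC[C@H]1Cc1ccccc1 | intermediate
4 | geranyl bromide, (2E)-1-bromo-3,7-dimethylocta-2,6-diene | CC(C)=CCC/C(C)=C/CBr | starting material
5 | tert-butyl (4S,6E)-4-{[(4R)-4-benzyl-2-oxo-1,3-oxazolidin-3-yl]carbonyl}-7,11-dimethyldodeca-6,10-dienoate | CC(C)=CCC/C(C)=C/C[C@@H](C(=O)N1C(=O)OC[C@H]1Cc1ccccc1)CCC(=O)OC(C)(C)C | intermediate
6 | 5-tert-butyl 1-methyl (2S)-2-geranylpentanedioate | CC(C)=CCC/C(C)=C/C[C@@H](C(=O)OC)CCC(=O)OC(C)(C)C | intermediate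
7 | tert-butyl (4S,6E)-4-(2-hydroxypropan-2-yl)-7,11-dimethyldodeca-6,10-dienoate | CC(C)=CCC/C(C)=C/C[C@@H](C(C)(C)O)CCC(=O)OC(C)(C)C | intermediate (not isolated)
8 | (5S)-5-geranyl-6,6-dimethyloxan-2-one | CC(C)=CCC/C(C)=C/C[C@@H]1CCC(=O)OC1(C)C | intermediate
9 | prenyl bromide, 1-bromo-3-methylbut-2-ene | CC(C)=CCBr | starting material
10 | (3RS,5R)-5-geranyl-6,6-dimethyl-3-prenyloxan-2-one | CC(C)=CCC/C(C)=C/C[C@@H]1CC(CC=C(C)C)C(=O)OC1(C)C | intermediate
11 | (3R)-3-geranyl-2,2-dimethyl-5-prenyl-3,4-dihydro-2H-pyran-6-yl diphenyl phosphate | CC(C)=CCC/C(C)=C/C[C@@H]1CC(CC=C(C)C)=C(OP(=O)(Oc2ccccc2)Oc2ccccc2)OC1(C)C | intermediate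
12 | 2,2,6-trimethyl-4H-1,3-dioxin-4-one | CC1=CC(=O)OC(C)(C)O1 | starting material
13 | chlorozinc dienolate of 12 (6-methylidene form, O-bound zinc) | C=C1C=C(O[Zn]Cl)OC(C)(C)O1 | intermediate (not isolated)
14 | 6-{[(3R)-3-geranyl-2,2-dimethyl-5-prenyl-3,4-dihydro-2H-pyran-6-yl]methyl}-2,2-dimethyl-4H-1,3-dioxin-4-one | CC(C)=CCC/C(C)=C/C[C@@H]1CC(CC=C(C)C)=C(CC2=CC(=O)OC(C)(C)O2)OC1(C)C | intermediate
15 | 4-[(3R)-3-geranyl-2,2-dimethyl-5-prenyl-3,4-dihydro-2H-pyran-6-yl]but-1-ene-1,3-dione (acylketene) | CC(C)=CCC/C(C)=C/C[C@@H]1CC(CC=C(C)C)=C(CC(=O)C=C=O)OC1(C)C | intermediate (not isolated)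
16 | zwitterion: enolate of 4-prenyl-4-[(2R)-2-geranyl-3-methylbutyl]cyclohexane-1,3,5-trione with the tertiary cation at C8 | CC(C)=CCC/C(C)=C/C[C@H](CC1(CC=C(C)C)C(=O)CC(=O)C=C1[O-])[C+](C)C | intermediate (not isolated)
17 | oxa-bridged enol ether (O9–C8 bonded isomer of 18, C5 epimers) | CC(C)=CCC/C(C)=C/C[C@@H]1CC2(CC=C(C)C)C(=O)CC(=O)C=C2OC1(C)C | intermediate (not isolated)
18 | (1R,5S,7R)-7-geranyl-8,8-dimethyl-5-prenylbicyclo[3.3.1]nonane-2,4,9-trione | CC(C)=CCC/C(C)=C/C[C@@H]1C[C@]2(CC=C(C)C)C(=O)[C@@H](C(=O)CC2=O)C1(C)C | intermediate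
19 | (1R,5S,7R)-7-geranyl-2-methoxy-8,8-dimethyl-5-prenylbicyclo[3.3.1]non-2-ene-4,9-dione | CC(C)=CCC/C(C)=C/C[C@@H]1C[C@]2(CC=C(C)C)C(=O)[C@@H](C(OC)=CC2=O)C1(C)C | intermediate
20 | (1R,5S,7R)-7-geranyl-2-methoxy-8,8-dimethyl-1,5-diprenylbicyclo[3.3.1]non-2-ene-4,9-dione | CC(C)=CCC/C(C)=C/C[C@@H]1C[C@]2(CC=C(C)C)C(=O)[C@@](CC=C(C)C)(C(OC)=CC2=O)C1(C)C | intermediate
21 | 3,4-dihydroxybenzoic acid | OC(=O)c1ccc(O)c(O)c1 | starting material
22 | tert-butyldimethylsilyl 3,4-bis(tert-butyldimethylsilyloxy)benzoate | CC(C)(C)[Si](C)(C)OC(=O)c1ccc(O[Si](C)(C)C(C)(C)C)c(O[Si](C)(C)C(C)(C)C)c1 | intermediate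
23 | 3,4-bis(tert-butyldimethylsilyloxy)benzoyl chloride | CC(C)(C)[Si](C)(C)Oc1ccc(C(=O)Cl)cc1O[Si](C)(C)C(C)(C)C | intermediate
24 | (1R,5R,7R)-3-[3,4-bis(tert-butyldimethylsilyloxy)benzoyl]-7-geranyl-2-methoxy-8,8-dimethyl-1,5-diprenylbicyclo[3.3.1]non-2-ene-4,9-dione | CC(C)=CCC/C(C)=C/C[C@@H]1C[C@]2(CC=C(C)C)C(=O)[C@@](CC=C(C)C)(C(OC)=C(C(=O)c3ccc(O[Si](C)(C)C(C)(C)C)c(O[Si](C)(C)C(C)(C)C)c3)C2=O)C1(C)C | intermediate
25 | oblongifolin B | CC(C)=CCC/C(C)=C/C[C@@H]1C[C@]2(CC=C(C)C)C(=O)[C@@](CC=C(C)C)(C(=O)C(C(=O)c3ccc(O)c(O)c3)=C2O)C1(C)C | target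

**Totals and risks**

Total step count: 14. Longest linear sequence: 12 (steps 1–10, 13, 14).

Step 8. The ring double bond may migrate into conjugation with the dioxinone before the ketene forms, the cation may be captured at oxygen without return, or the C8 cation may lose a proton. The fallback uses known reactions and builds ring B before ring A. It sets out from lactone 10: Petasis methylenation (Cp2TiMe2, PhMe, 70 °C) should give the exocyclic enol ether (3R)-3-geranyl-2,2-dimethyl-6-methylidene-5-prenyloxane F1. A Lewis-acid promoted Ferrier-type O-to-C rearrangement (Me2AlCl, CH2Cl2, −78 °C) then moves C8 from oxygen to the methylidene carbon and gives (2RS,4R)-4-geranyl-5,5-dimethyl-2-prenylcyclohexan-1-one F2, whose carbonyl becomes C9. The thermodynamic silyl enol ether {[(4R)-4-geranyl-5,5-dimethyl-2-prenylcyclohex-1-en-1-yl]oxy}trimethylsilane F3 (TMSCl, NaI, Et3N, MeCN) is then annulated with malonyl dichloride (Effenberger cyclisation, then KOH, BnEt3NCl), the malonyl unit bridging C5 and C1 anti to the geranyl group. The route is rejoined at 18.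

Step 10. Deprotonation may occur at vinylic C3 instead of the bridgehead, or alkylation of the hindered bridgehead carbanion next to the gem-dimethyl carbon may be slow. The fallback replaces the two-electron alkylation by bridgehead radical chemistry. It sets out from 19: lithiation and quench with the small electrophile I2 (LiTMP, THF, −78 °C; I2) should give the 1-iodo analogue of 19 F4. Keck allylation (allyltributylstannane, Et3B, air, PhH) gives the 1-allyl analogue of 19 F5, and olefin cross-metathesis with 2-methylbut-2-ene (second-generation Grubbs catalyst, CH2Cl2, 40 °C) turns the allyl into the prenyl group. The route is rejoined at 20.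

Step 7. The dienolate may couple at its α- instead of its γ-carbon, oxidative addition into the tetrasubstituted ketene acetal phosphate may be slow, or the basic medium may shift the ring double bond. The fallback sets out from lactone 10 and dioxinone 12: the lithium dienolate of 12 (LDA, THF, −78 °C) is added to the lactone carbonyl to give the lactol 6-{[(3R)-3-geranyl-6-hydroxy-2,2-dimethyl-5-prenyloxan-6-yl]methyl}-2,2-dimethyl-4H-1,3-dioxin-4-one F6. Dehydration with Burgess reagent (PhMe, 50 °C), with chromatographic removal of the exocyclic isomer, rejoins the route at 14.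

Further compounds
F1 | step 8 | (3R)-3-geranyl-2,2-dimethyl-6-methylidene-5-prenyloxane | CC(C)=CCC/C(C)=C/C[C@@H]1CC(CC=C(C)C)C(=C)OC1(C)C
F2 | step 8 | (2RS,4R)-4-geranyl-5,5-dimethyl-2-prenylcyclohexan-1-one | CC(C)=CCC/C(C)=C/C[C@@H]1CC(CC=C(C)C)C(=O)CC1(C)C
F3 | step 8 | {[(4R)-4-geranyl-5,5-dimethyl-2-prenylcyclohex-1-en-1-yl]oxy}trimethylsilane | CC(C)=CCC/C(C)=C/C[C@@H]1CC(CC=C(C)C)=C(O[Si](C)(C)C)CC1(C)C
F4 | step 10 | 1-iodo analogue of 19 | CC(C)=CCC/C(C)=C/C[C@@H]1C[C@]2(CC=C(C)C)C(=O)[C@@](I)(C(OC)=CC2=O)C1(C)C
F5 | step 10 | 1-allyl analogue of 19 | CC(C)=CCC/C(C)=C/C[C@@H]1C[C@]2(CC=C(C)C)C(=O)[C@@](CC=C)(C(OC)=CC2=O)C1(C)C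
F6 | step 7 | 6-{[(3R)-3-geranyl-6-hydroxy-2,2-dimethyl-5-prenyloxan-6-yl]methyl}-2,2-dimethyl-4H-1,3-dioxin-4-one | CC(C)=CCC/C(C)=C/C[C@@H]1CC(CC=C(C)C)C(O)(CC2=CC(=O)OC(C)(C)O2)OC1(C)C
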